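**Retrosynthetic overview**

1. The strategy rests on the quaternary C3a of the cis-hydrindane core: it carries the lactone carbonyl C8 and the cyclopentane bond C3a–C3, and is flanked by C4–Br trans to that bond. An anti 1,2-shift of a ring carbon onto a bromonium ion from a neighbouring carbinol produces exactly this array. Labels follow hydrindane numbering; C8 is the lactone carbon and ring A is the bromocyclohexanol.
2. Last bonds: C1–CH2 by nickel-catalysed decarboxylative coupling of a C1 enol triflate with the ring A acetic acid active ester, then hydrogenation at C1. Lactone C8–O by lactol oxidation.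
3. Key disconnection: C3a–C3 and C4–Br by bromonium semipinacol ring contraction of an octalinol (C8 carbinol, C3a=C4 alkene, C1 ketal, C7 silyl ether).
4. Octalinol: ring 2 by ring-closing metathesis, C7 by chelate-controlled Grignard addition, C7a by conjugate addition of a dithiane anion to the enone ketal, C8 and absolute configuration by CBS reduction with separation of diastereomers. Ring A: bromonium cyclisation of a β-keto ester from 6-methylhept-5-en-2-one, resolution, acetate enolate addition.
5. Ring order: ring 1 (present from the start) → ring 2 (metathesis) → cyclopentane by contraction of ring 1 → lactone; ring A is made separately and joined last.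

Key step: step 8

Remark: compounds 4–12 and 22–24 are racemic; where two stereocentres are present the name and SMILES give the enantiomer that is carried on. α is the face of H-7a, β the opposite face.

**Route**

Step 1
Reactants: 1 1,4-dioxaspiro[4.5]dec-6-en-8-one; 2 2-methyl-1,3-dithiane
Product: 5 (±)-tert-butyldimethyl{[6-(2-methyl-1,3-dithian-2-yl)-1,4-dioxaspiro[4.5]dec-7-en-8-yl]oxy}silane, via 2-lithio-2-methyl-1,3-dithiane 3 (not isolated), via lithium enolate 4 (not isolated)
Conditions: 2, n-BuLi, THF, −30 °C; HMPA, then 1, −78 °C; TBSCl, −78 → 0 °C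
Reagents that add atoms: tert-butyldimethylsilyl chloride, CC(C)(C)[Si](C)(C)Cl
Why: Conjugate addition of a sulfur-stabilised acyl-anion equivalent, steered to 1,4-addition by HMPA, followed by O-silylation of the regiodefined enolate, should mask the C8 ketone and fix the C8=C3a enol regiochemistry for step 5, with C7a formed as a racemate.

Step 2
Reactants: 5
Product: 6 (±)-1-{8-[(tert-butyldimethylsilyl)oxy]-1,4-dioxaspiro[4.5]dec-7-en-6-yl}ethan-1-one
Conditions: MeI, NaHCO3, MeCN/H2O (9:1), 40 °C
Reagents that add atoms: water, O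
Why: Alkylative dithiane hydrolysis (S-methylation, then hydrolysis of the sulfonium salt) is neutral and non-oxidising under bicarbonate buffering, so the silyl enol ether and the dioxolane should survive.

Step 3
Reactants: 6
Product: 7 rac-(2S)-2-{(6S)-8-[(tert-butyldimethylsilyl)oxy]-1,4-dioxaspiro[4.5]dec-7-en-6-yl}hex-5-en-2-ol
Conditions: MgBr2·OEt2, CH2Cl2, −78 °C; CH2=CHCH2CH2MgBr (Et2O), −78 °C
Reagents that add atoms: but-3-en-1-ylmagnesium bromide, C=CCC[Mg]Br
Why: Grignard addition under Cram chelate control, with magnesium bridging the C7 carbonyl and a dioxolane oxygen on C1, should bring the butenyl group in from the side of the C7a hydrogen and away from C3a, which sets C7 with its oxygen on the face of H-7a once ring 2 is closed, while the enol ether keeps C8 inert.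

Step 4
Reactants: 7
Product: 8 rac-tert-butyldimethyl{[(6S)-6-{(2S)-2-[(triethylsilyl)oxy]hex-5-en-2-yl}-1,4-dioxaspiro[4.5]dec-7-en-8-yl]oxy}silane
Conditions: TESOTf, 2,6-lutidine, CH2Cl2, −78 → 0 °C
Reagents that add atoms: triethylsilyl trifluoromethanesulfonate, CC[Si](CC)(CC)OS(=O)(=O)C(F)(F)F
Why: Silylation of the hindered tertiary alcohol with a silyl triflate and a hindered base gives the TES ether that later keeps the C7 oxygen from opening the bromonium ion.

Step 5
Reactants: 8
Product: 11 rac-(6S)-7-methylidene-6-{(2S)-2-[(triethylsilyl)oxy]hex-5-en-2-yl}-1,4-dioxaspiro[4.5]decan-8-one, via Mannich base 9 (not isolated), via methiodide 10 (not isolated)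
Conditions: CH2=NMe2+ I−, CH2Cl2, 0 °C → rt; MeI, Et2O; aq. NaHCO3, CH2Cl2, rt
Reagents that add atoms: N,N-dimethylmethyleneiminium iodide, C=[N+](C)C.[I-]
Why: Mannich reaction of the silyl enol ether with the iminium salt occurs only at C3a, and quaternisation followed by E1cB loss of trimethylamine should give the exo-methylene ketone without regiochemical ambiguity.

Step 6
Reactants: 11
Product: 12 rac-(8'S,8a'S)-8'-methyl-8'-[(triethylsilyl)oxy]-2',3',6',7',8',8a'-hexahydrospiro[1,3-dioxolane-2,1'-naphthalen]-4'-one
Conditions: second-generation Grubbs catalyst RuCl2(=CHPh)(PCy3)(H2IMes) (5 mol %), CH2Cl2 (5 mM), 40 °C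
Reagents that add atoms: none
Why: Ring-closing metathesis of the terminal alkene onto the 1,1-disubstituted enone alkene closes six-membered ring 2 with loss of ethene and places the trisubstituted alkene at C3a=C4.

Step 7
Reactants: 12
Product: 13 (4'S,8'S,8a'S)-8'-methyl-8'-[(triethylsilyl)oxy]-3',4',6',7',8',8a'-hexahydro-2'H-spiro[1,3-dioxolane-2,1'-naphthalen]-4'-ol
Conditions: (R)-2-methyl-CBS-oxazaborolidine (1 equiv), catecholborane, toluene, −78 °C; chromatography to remove the C4' epimer that forms from the other enantiomer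
Reagents that add atoms: none
Why: Corey–Bakshi–Shibata reduction under reagent control (alkenyl carbon C3a as the large group) should give the S carbinol from both enantiomers of 12, so the (8'S,8a'S) enantiomer gives 13 with the pseudo-axial hydroxyl cis to H-7a while its antipode gives a separable diastereomer, a divergent resolution that sets C8 and the absolute configuration together.

Step 8
Reactants: 13
Product: 14 (3a'R,4'R,7'S,7a'S)-4'-bromo-7'-methyl-7'-[(triethylsilyl)oxy]octahydrospiro[1,3-dioxolane-2,1'-indene]-3a'-carbaldehyde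
Conditions: NBS (1.05 equiv), NaHCO3 (solid), CH2Cl2, −40 → 0 °C, dark
Reagents that add atoms: N-bromosuccinimide, O=C1CCC(=O)N1Br
Why: Proposed new method: NBS should form the bromonium ion on the α face of the C3a=C4 alkene, the face of the pseudo-axial C8 hydroxyl and of H-7a, and the C8–C3 ring bond, held on the β face at about 50° to the alkene plane by the chair of ring 1, then shifts to C3a anti to bromine while the carbinol oxygen closes to the aldehyde and the proton passes to succinimide. The closest known reaction types are the halonium-induced semipinacol rearrangement of allylic alcohols to β-halo carbonyl compounds (known as 1,2-shifts and ring expansions) and the ring-contracting semipinacol rearrangement of cyclic 2,3-epoxy alcohols. The cyclopentane (C1–C2–C3–C3a–C7a) is closed by a 1,2-alkyl shift that contracts cyclohexanol ring 1, not by cyclisation of a chain, so the only geometric demand is overlap of the migrating bond with the developing p orbital at C3a. C3a is set because the tether through C2–C1–C7a lets C3 arrive only on the β face, which pushes the formyl group to the α face (cis fusion with H-7a), and C4 is set by anti addition, with bromine α, trans to C3 and cis to the formyl group. The step needs carbon to migrate in place of hydride and the bromonium ion to form syn to the hydroxyl: the C8 hydrogen lies in the nodal plane of the alkene and cannot shift, the hydroxyl can guide NBS by hydrogen bonding, the β face is screened by the axial C7 methyl group and by ring 1, and the C7 oxygen is silylated so that it does not open the bromonium ion.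

Step 9
Reactants: 14
Product: 15 (3aR,4R,7S,7aS)-4-bromo-7-hydroxy-7-methyl-1-oxooctahydro-1H-indene-3a-carbaldehyde as its cyclic hemiacetal between C8 and the C7 oxygen (lactol; both C8 anomers)
Conditions: 1 M aq. HCl, THF, 25 °C
Reagents that add atoms: water, O
Why: Acid hydrolysis removes the TES ether and the dioxolane, and the freed C7 hydroxyl, which sits on the α face next to the α formyl group, should close onto C8 as the five-membered lactol.

Step 10
Reactants: 15
Product: 16 (3aR,4R,7S,7aS)-4-bromo-7-hydroxy-7-methyl-1-oxooctahydro-1H-indene-3a-carboxylic acid 3a,7-lactone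
Conditions: PhI(OAc)2, TEMPO (10 mol %), CH2Cl2, 25 °C
Reagents that add atoms: none
Why: Oxoammonium oxidation of a lactol to the lactone is selective here because the ketone and the secondary bromide are inert and no other carbinol is present.

Step 11
Reactants: 16
Product: 18 C1 enol triflate of 16 (C1=C2 alkene, triflyloxy group on C1; 3aR,4R,7S,7aS), via potassium enolate 17 (not isolated)
Conditions: KN(SiMe3)2, THF, −78 °C; PhNTf2, −78 → −30 °C
Reagents that add atoms: N-phenylbis(trifluoromethanesulfonimide), O=S(=O)(N(c1ccccc1)S(=O)(=O)C(F)(F)F)C(F)(F)F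
Why: Kinetic deprotonation by the bulky amide at the open C2 methylene in preference to the neopentyl C7a methine, then O-triflation of the enolate, gives the C1=C2 enol triflate, and loss of the lactone oxygen from C7 is avoided because no C7a enolate forms and the bridged C7–O bond lies near the nodal plane of such an enolate.

Step 12
Reactants: 19 6-methylhept-5-en-2-one
Product: 21 methyl 7-methyl-3-oxooct-6-enoate, via sodium enolate 20 (not isolated)
Conditions: NaH, (MeO)2CO, THF, reflux; aq. HCl work-up
Reagents that add atoms: dimethyl carbonate, COC(=O)OC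
Why: Claisen-type C-acylation of the methyl ketone enolate by dimethyl carbonate is driven by formation of the stabilised β-keto ester enolate.

Step 13
Reactants: 21
Product: 22 (±)-methyl 3-bromo-2,2-dimethyl-6-oxocyclohexane-1-carboxylate (C1 epimerisable)
Conditions: Et2SBr·SbCl5Br (1.1 equiv), MeNO2, −25 °C, 5 min
Reagents that add atoms: bromodiethylsulfonium bromopentachloroantimonate, CC[S+](Br)CC.Br[Sb-](Cl)(Cl)(Cl)(Cl)Cl
Why: Bromonium-induced cation–olefin cyclisation terminated by the β-keto ester enol (6-endo closure at the dimethyl-substituted carbon through a chair transition state) places bromine next to the new quaternary carbon and gives a racemate.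

Step 14
Reactants: 22
Product: 24 (±)-4-bromo-3,3-dimethylcyclohexan-1-one, via keto acid 23 (not isolated)
Conditions: 48% aq. HBr, AcOH, 90 °C
Reagents that add atoms: none
Why: Acid hydrolysis of the methyl ester and thermal decarboxylation of the β-keto acid give the ketone, and HBr as the acid rules out halide exchange at the secondary bromide.

Step 15
Reactants: 24
Product: 25 (R)-4-bromo-3,3-dimethylcyclohexan-1-one
Conditions: preparative HPLC on a chiral stationary phase (amylose tris(3,5-dimethylphenylcarbamate)), hexane/i-PrOH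
Reagents that add atoms: none
Why: Chromatographic resolution of the racemate supplies the R enantiomer, whose configuration is to be confirmed by anomalous-dispersion X-ray analysis of a crystalline derivative, since no reliable enantioselective bromocyclisation exists for this substrate.

Step 16
Reactants: 25
Product: 26 tert-butyl 2-[(1S,4R)-4-bromo-1-hydroxy-3,3-dimethylcyclohexyl]acetate
Conditions: LiN(i-Pr)2, t-BuOAc, THF, −78 °C; then 25, −78 °C; chromatography to remove the C1 epimer
Reagents that add atoms: tert-butyl acetate, CC(=O)OC(C)(C)C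
Why: Aldol-type addition of the ester enolate from the equatorial side, because the axial 3-methyl group blocks axial attack, gives the axial tertiary alcohol, and the adduct formed through the chair with equatorial bromine (hydroxyl cis to bromine) is 26, which is separated from the epimer that arises from the other chair.

Step 17
Reactants: 26
Product: 28 2-[(1S,4R)-4-bromo-3,3-dimethyl-1-(triethylsilyloxy)cyclohexyl]acetic acid, via silyl ester 27 (not isolated)
Conditions: TESOTf (3 equiv), 2,6-lutidine, CH2Cl2, 0 °C → rt; then pH 5 aq. buffer/THF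
Reagents that add atoms: triethylsilyl trifluoromethanesulfonate, CC[Si](CC)(CC)OS(=O)(=O)C(F)(F)F
Why: The silyl triflate silylates the tertiary alcohol and converts the tert-butyl ester into the silyl ester with loss of isobutene, and the labile silyl ester hydrolyses on work-up, so protection and ester cleavage occur without base that could cause retro-aldol cleavage.

Step 18
Reactants: 28
Product: 29 1,3-dioxoisoindolin-2-yl 2-[(1S,4R)-4-bromo-3,3-dimethyl-1-(triethylsilyloxy)cyclohexyl]acetate
Conditions: N-hydroxyphthalimide, N,N'-diisopropylcarbodiimide, DMAP (cat.), CH2Cl2, 25 °C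
Reagents that add atoms: N-hydroxyphthalimide, ON1C(=O)c2ccccc2C1=O
Why: Carbodiimide (Steglich-type) esterification with N-hydroxyphthalimide gives the redox-active ester.

Step 19
Reactants: 18; 29
Product: 30 C1=C2 alkene analogue of 31 (ring A methylene group on C1; all stereocentres as in 31 except C1, which is sp2)
Conditions: NiBr2(dme) (20 mol %), 4,4'-di-tert-butyl-2,2'-bipyridine (20 mol %), Zn powder, DMA, 25 °C; 29 in 1.5-fold excess
Reagents that add atoms: none
Why: Nickel-catalysed reductive decarboxylative alkenylation (cross-electrophile coupling) should turn the active ester into the primary alkyl radical, which is captured by the alkenylnickel species from the triflate, because the N-acyloxyphthalimide is reduced far more easily than the two hindered secondary C–Br bonds and no stereocentre is touched.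

Step 20
Reactants: 30
Product: 31 (1R,3aR,4R,7S,7aS)-4-bromo-1-{[(1R,4R)-4-bromo-3,3-dimethyl-1-(triethylsilyloxy)cyclohexyl]methyl}-7-hydroxy-7-methyloctahydro-1H-indene-3a-carboxylic acid 3a,7-lactone
Conditions: [Ir(cod)(PCy3)(py)]PF6 (10 mol %), H2 (1 atm), CH2Cl2, 25 °C
Reagents that add atoms: none
Why: Homogeneous hydrogenation with the cationic iridium catalyst, which tolerates alkyl bromides, should deliver hydrogen to the convex α face of the cyclopentene, the face of H-7a to which the lactone carbonyl can also guide the metal, because the β face is covered by ring 2 and the C7 methyl group, and this sets C1 with the side chain β.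

Step 21
Reactants: 31
Product: 32 (1R,3aR,4R,7S,7aS)-4-bromo-1-{[(1R,4R)-4-bromo-1-hydroxy-3,3-dimethylcyclohexyl]methyl}-7-hydroxy-7-methyloctahydro-1H-indene-3a-carboxylic acid 3a,7-lactone (CNP0282702.1)
Conditions: HF·pyridine, pyridine/THF, 0 → 25 °C
Reagents that add atoms: none
Why: Fluoride-mediated cleavage of the tertiary TES ether under buffered, non-basic conditions should leave the lactone and both secondary bromides untouched.

**Compound list**

1 | 1,4-dioxaspiro[4.5]dec-6-en-8-one | O=C1C=CC2(CC1)OCCO2 | starting material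
2 | 2-methyl-1,3-dithiane | CC1SCCCS1 | starting material
3 | 2-lithio-2-methyl-1,3-dithiane | [Li]C1(C)SCCCS1 | intermediate (not isolated)
4 | lithium 6-(2-methyl-1,3-dithian-2-yl)-1,4-dioxaspiro[4.5]dec-7-en-8-olate (racemic) | [Li]OC1=CC(C2(CC1)OCCO2)C3(C)SCCCS3 | intermediate (not isolated)
5 | (±)-tert-butyldimethyl{[6-(2-methyl-1,3-dithian-2-yl)-1,4-dioxaspiro[4.5]dec-7-en-8-yl]oxy}silane | CC(C)(C)[Si](C)(C)OC1=CC(C2(CC1)OCCO2)C3(C)SCCCS3 | intermediate
6 | (±)-1-{8-[(tert-butyldimethylsilyl)oxy]-1,4-dioxaspiro[4.5]dec-7-en-6-yl}ethan-1-one | CC(=O)C1C=C(O[Si](C)(C)C(C)(C)C)CCC12OCCO2 | intermediate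
7 | rac-(2S)-2-{(6S)-8-[(tert-butyldimethylsilyl)oxy]-1,4-dioxaspiro[4.5]dec-7-en-6-yl}hex-5-en-2-ol | CC(C)(C)[Si](C)(C)OC1=C[C@H](C2(CC1)OCCO2)[C@@](C)(O)CCC=C | intermediate
8 | triethylsilyl ether of 7 (racemic) | CC(C)(C)[Si](C)(C)OC1=C[C@H](C2(CC1)OCCO2)[C@@](C)(O[Si](CC)(CC)CC)CCC=C | intermediate
9 | rac-(6S)-7-[(dimethylamino)methyl]-6-{(2S)-2-[(triethylsilyl)oxy]hex-5-en-2-yl}-1,4-dioxaspiro[4.5]decan-8-one (C7 epimers) | O=C1CCC2(OCCO2)[C@@H](C1CN(C)C)[C@@](C)(O[Si](CC)(CC)CC)CCC=C | intermediate (not isolated)
10 | N-methyl ammonium iodide of 9 | O=C1CCC2(OCCO2)[C@@H](C1C[N+](C)(C)C)[C@@](C)(O[Si](CC)(CC)CC)CCC=C.[I-] | intermediate (not isolated)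
11 | rac-(6S)-7-methylidene-6-{(2S)-2-[(triethylsilyl)oxy]hex-5-en-2-yl}-1,4-dioxaspiro[4.5]decan-8-one | O=C1CCC2(OCCO2)[C@@H](C1=C)[C@@](C)(O[Si](CC)(CC)CC)CCC=C | intermediate
12 | rac-(8'S,8a'S)-8'-methyl-8'-[(triethylsilyl)oxy]-2',3',6',7',8',8a'-hexahydrospiro[1,3-dioxolane-2,1'-naphthalen]-4'-one | O=C1CCC2(OCCO2)[C@H]3C1=CCC[C@]3(C)O[Si](CC)(CC)CC | intermediate
13 | (4'S,8'S,8a'S)-8'-methyl-8'-[(triethylsilyl)oxy]-3',4',6',7',8',8a'-hexahydro-2'H-spiro[1,3-dioxolane-2,1'-naphthalen]-4'-ol (key-step precursor) | O[C@H]1CCC2(OCCO2)[C@H]3C1=CCC[C@]3(C)O[Si](CC)(CC)CC | intermediate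
14 | (3a'R,4'R,7'S,7a'S)-4'-bromo-7'-methyl-7'-[(triethylsilyl)oxy]octahydrospiro[1,3-dioxolane-2,1'-indene]-3a'-carbaldehyde (key-step product) | O=C[C@@]12CCC3(OCCO3)[C@@H]1[C@@](C)(O[Si](CC)(CC)CC)CC[C@H]2Br | intermediate
15 | keto lactol: cyclic C8 hemiacetal of (3aR,4R,7S,7aS)-4-bromo-7-hydroxy-7-methyl-1-oxooctahydro-1H-indene-3a-carbaldehyde | O=C1CC[C@@]23C(O)O[C@@](C)(CC[C@H]2Br)[C@@H]13 | intermediate
16 | (3aR,4R,7S,7aS)-4-bromo-7-hydroxy-7-methyl-1-oxooctahydro-1H-indene-3a-carboxylic acid 3a,7-lactone | O=C1CC[C@@]23C(=O)O[C@@](C)(CC[C@H]2Br)[C@@H]13 | intermediate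
17 | potassium C1=C2 enolate of 16 | [K]OC1=CC[C@@]23C(=O)O[C@@](C)(CC[C@H]2Br)[C@@H]13 | intermediate (not isolated)
18 | C1 enol triflate of 16 (C1=C2) | O=S(=O)(OC1=CC[C@@]23C(=O)O[C@@](C)(CC[C@H]2Br)[C@@H]13)C(F)(F)F | intermediate
19 | 6-methylhept-5-en-2-one | CC(=O)CCC=C(C)C | starting material
20 | sodium 6-methylhepta-1,5-dien-2-olate | [Na]OC(=C)CCC=C(C)C | intermediate (not isolated)
21 | methyl 7-methyl-3-oxooct-6-enoate | COC(=O)CC(=O)CCC=C(C)C | intermediate
22 | (±)-methyl 3-bromo-2,2-dimethyl-6-oxocyclohexane-1-carboxylate | COC(=O)C1C(=O)CCC(Br)C1(C)C | intermediate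
23 | (±)-3-bromo-2,2-dimethyl-6-oxocyclohexane-1-carboxylic acid | OC(=O)C1C(=O)CCC(Br)C1(C)C | intermediate (not isolated)
24 | (±)-4-bromo-3,3-dimethylcyclohexan-1-one | CC1(C)CC(=O)CCC1Br | intermediate
25 | (R)-4-bromo-3,3-dimethylcyclohexan-1-one | CC1(C)CC(=O)CC[C@H]1Br | intermediate
26 | tert-butyl 2-[(1S,4R)-4-bromo-1-hydroxy-3,3-dimethylcyclohexyl]acetate | CC1(C)C[C@](O)(CC(=O)OC(C)(C)C)CC[C@H]1Br | intermediate
27 | triethylsilyl 2-[(1S,4R)-4-bromo-3,3-dimethyl-1-(triethylsilyloxy)cyclohexyl]acetate | CC1(C)C[C@](O[Si](CC)(CC)CC)(CC(=O)O[Si](CC)(CC)CC)CC[C@H]1Br | intermediate (not isolated)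
28 | 2-[(1S,4R)-4-bromo-3,3-dimethyl-1-(triethylsilyloxy)cyclohexyl]acetic acid | CC1(C)C[C@](O[Si](CC)(CC)CC)(CC(=O)O)CC[C@H]1Br | intermediate
29 | 1,3-dioxoisoindolin-2-yl 2-[(1S,4R)-4-bromo-3,3-dimethyl-1-(triethylsilyloxy)cyclohexyl]acetate | CC1(C)C[C@](O[Si](CC)(CC)CC)(CC(=O)ON2C(=O)c3ccccc3C2=O)CC[C@H]1Br | intermediate
30 | C1=C2 alkene analogue of 31 | CC1(C)C[C@](O[Si](CC)(CC)CC)(CC2=CC[C@@]34C(=O)O[C@@](C)(CC[C@H]3Br)[C@@H]24)CC[C@H]1Br | intermediate
31 | ring A triethylsilyl ether of the target | CC1(C)C[C@](O[Si](CC)(CC)CC)(C[C@H]2CC[C@@]34C(=O)O[C@@](C)(CC[C@H]3Br)[C@@H]24)CC[C@H]1Br | intermediate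
32 | CNP0282702.1 | CC1(C)C[C@](O)(C[C@H]2CC[C@@]34C(=O)O[C@@](C)(CC[C@H]3Br)[C@@H]24)CC[C@H]1Br | target

**Step count**

Total: 21 steps. Longest linear sequence: 14 steps (steps 1–11 and 19–21); the ring A branch is steps 12–18.

**Steps most likely to fail**

Step 8 (proposed new method). What may go wrong: the bromonium ion forms on the β face and is opened by the hydroxyl or the silyl ether oxygen, or the ring carbon fails to shift, so no contraction takes place. The fallback uses known chemistry, sets out from 13 and returns at 16. Hydroxyl-directed epoxidation of 13 with VO(acac)2 and t-BuOOH should give the α-epoxy alcohol F1. BF3·OEt2 at −78 °C then triggers the established semipinacol rearrangement of a 2,3-epoxy alcohol, the same C3 shift with ring contraction, to the β-hydroxy aldehyde F2 with the C4 hydroxyl α. HF·pyridine gives the lactol F3, and Dess–Martin periodinane oxidises the lactol and the C4 carbinol to the keto lactone F4. LiBH(s-Bu)3 reduces the C4 ketone from the open α side to the axial β alcohol F5. Tf2O/pyridine gives the triflate F6, which Bu4NBr displaces with inversion to the α bromide F7; this displacement next to a quaternary carbon is the weak point of the fallback. Aqueous HCl removes the dioxolane to give 16.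

Step 19. What may go wrong: low-valent nickel abstracts bromine from the two secondary C–Br bonds in competition with reduction of the active ester, giving reduced or scrambled products. The fallback sets out from 16 and 25 and returns at 32. Takai–Lombardo methylenation (Zn, CH2Br2, TiCl4) of the C1 ketone of 16 gives the exocyclic alkene F8. Hydroboration with 9-BBN from the α face and oxidation with NaBO3 give the primary alcohol F9 with C1 set. I2, PPh3 and imidazole give the iodide F10. A samarium Barbier reaction (SmI2, THF/HMPA, −78 °C) of F10 with ketone 25 adds the primary alkyl group from the equatorial side and gives 32 after separation from its ring A carbinol epimer, so ring A needs neither the acetate homologation nor a protecting group.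

Step 3. What may go wrong: poor facial selectivity if the open Felkin–Anh transition state competes with the magnesium chelate, giving the C7 epimer. The fallback sets out from 1 and returns at 7 by introducing the two C7 substituents in the reverse order. 2-(But-3-en-1-yl)-1,3-dithiane F11 (from 1,3-dithiane, n-BuLi and 4-bromobut-1-ene) is lithiated and added to 1 as in step 1 to give the silyl enol ether F12. MeI/NaHCO3 hydrolysis gives the butenyl ketone F13. MeLi in THF at −78 °C, where no chelate is expected, should then add anti to the ketal carbon C1 (Felkin–Anh model), which gives the C7 configuration of 7.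

**Further compounds**

F1 | step 8 | α-epoxy alcohol: 4a',5'-epoxide of 13 on the face of the hydroxyl | O[C@H]1CCC2(OCCO2)[C@H]3[C@@]14O[C@@H]4CC[C@]3(C)O[Si](CC)(CC)CC
F2 | step 8 | C4 α-hydroxy analogue of 14 | O=C[C@@]12CCC3(OCCO3)[C@@H]1[C@@](C)(O[Si](CC)(CC)CC)CC[C@H]2O
F3 | step 8 | C1 dioxolane lactol with C4 α-hydroxyl | O1CCOC12CC[C@@]34C(O)O[C@@](C)(CC[C@H]3O)[C@@H]24
F4 | step 8 | C1 dioxolane lactone with C4 ketone | O1CCOC12CC[C@@]34C(=O)O[C@@](C)(CCC3=O)[C@@H]24
F5 | step 8 | C1 dioxolane lactone with C4 β-hydroxyl | O1CCOC12CC[C@@]34C(=O)O[C@@](C)(CC[C@@H]3O)[C@@H]24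
F6 | step 8 | C4 β-triflate of F5 | O1CCOC12CC[C@@]34C(=O)O[C@@](C)(CC[C@@H]3OS(=O)(=O)C(F)(F)F)[C@@H]24
F7 | step 8 | C1 dioxolane of 16 (C4 α-bromide) | O1CCOC12CC[C@@]34C(=O)O[C@@](C)(CC[C@H]3Br)[C@@H]24
F8 | step 19 | C1 methylidene analogue of 16 | C=C1CC[C@@]23C(=O)O[C@@](C)(CC[C@H]2Br)[C@@H]13
F9 | step 19 | (1S)-1-(hydroxymethyl) lactone | OC[C@H]1CC[C@@]23C(=O)O[C@@](C)(CC[C@H]2Br)[C@@H]13
F10 | step 19 | (1S)-1-(iodomethyl) lactone | IC[C@H]1CC[C@@]23C(=O)O[C@@](C)(CC[C@H]2Br)[C@@H]13
F11 | step 3 | 2-(but-3-en-1-yl)-1,3-dithiane | C=CCCC1SCCCS1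
F12 | step 3 | (±)-{[6-(2-(but-3-en-1-yl)-1,3-dithian-2-yl)-1,4-dioxaspiro[4.5]dec-7-en-8-yl]oxy}(tert-butyl)dimethylsilane | CC(C)(C)[Si](C)(C)OC1=CC(C2(CC1)OCCO2)C3(CCC=C)SCCCS3
F13 | step 3 | (±)-1-{8-[(tert-butyldimethylsilyl)oxy]-1,4-dioxaspiro[4.5]dec-7-en-6-yl}pent-4-en-1-one | C=CCCC(=O)C1C=C(O[Si](C)(C)C(C)(C)C)CCC12OCCO2
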